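**Retrosynthetic overview**
- The target is epicatechin-(4β→8)-epifisetinidol-(4β→8)-catechin; it comes from a benzyl-protected, bromine-capped trimer by one global hydrogenolysis.
- Lower interflavan bond (middle C4 to bottom C8): Lewis-acid coupling of a middle-unit 4-methoxy-2,3-cis-flavan-3-ol with tetra-O-benzylcatechin.
- Middle pyran ring: O1–C2 ring closure of a C2-symmetric 2-(flavan-4β-yl)resorcinol onto a cinnamaldehyde gives the flav-3-ene and sets C2. Bromohydrin, epoxide and methanolysis then put the C3 oxygen cis to the 2-aryl group.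
- That resorcinol comes from C-alkylation of cyclohexane-1,3-dione by the epicatechin C4 cation, then aromatisation. The dione reacts only at the carbon between its two oxygens, so the upper unit ends at C8 of the middle unit with no C6/C8 question.
- Ring order: top and bottom flavans are used intact from (−)-epicatechin and (+)-catechin; the middle A-ring is made first, then the middle pyran ring is closed.

Notation: α/β follow proanthocyanidin usage (the 2-aryl group of a 2R-flavan is α; a 4β substituent is trans to the 3-OH of a 2,3-cis unit). Ec* = 6,8-dibromo-5,7,3',4'-tetra-O-benzylepicatechin-4β-yl. ArB = 3,4-bis(benzyloxy)phenyl.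

**Step 1**
Reactants: 1 (−)-epicatechin
Product: 2 5,7,3',4'-tetra-O-benzylepicatechin
Conditions: BnBr, K2CO3, DMF, 0 °C to rt
Reagents that add atoms: benzyl bromide BrCc1ccccc1
Why: Williamson O-benzylation of the four phenols; the much less acidic secondary 3-OH stays free and no stereocentre is touched.

**Step 2**
Reactants: 2 5,7,3',4'-tetra-O-benzylepicatechin
Product: 4 6,8-dibromo-5,7,3',4'-tetra-O-benzyl-4β-(2-ethoxyethoxy)epicatechin, via 4β-(2-ethoxyethoxy) ether 3 (not isolated)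
Conditions: DDQ, 2-ethoxyethanol, CH2Cl2, rt; filter; NBS (2.1 equiv), CH2Cl2, −20 °C
Reagents that add atoms: 2-ethoxyethanol CCOCCO; N-bromosuccinimide O=C1CCC(=O)N1Br
Why: DDQ benzylic oxidation (hydride abstraction to the A-ring-stabilised C4 cation) with alcohol capture trans to the 3-OH gives the 4β-ether; electrophilic aromatic bromination then caps both free A-ring positions so this unit can no longer act as a nucleophile.

**Step 3**
Reactants: 4 6,8-dibromo-5,7,3',4'-tetra-O-benzyl-4β-(2-ethoxyethoxy)epicatechin; 5 cyclohexane-1,3-dione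
Product: 6 2-(Ec*)cyclohexane-1,3-dione
Conditions: 5 (3 equiv), TMSOTf (0.2 equiv), CH2Cl2–MeCN, −40 to −10 °C
Reagents that add atoms: none
Why: Lewis-acid ionisation of the C4 ether gives the flavan-4-yl cation, which C-alkylates the dione enol at C2 (SN1, Friedel–Crafts-type alkylation of a 1,3-dicarbonyl; O-alkylation is reversible) from the β-face, anti to the 3-OH and 2-aryl, which sets C4 of the top unit as in procyanidin couplings.

**Step 4**
Reactants: 6 2-(Ec*)cyclohexane-1,3-dione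
Product: 9 2-(Ec*)benzene-1,3-diol, via tris-TMS dienol ether 7 (not isolated), via tris-TMS aryl ether 8 (not isolated)
Conditions: TMSOTf (3.3 equiv), 2,6-lutidine, CH2Cl2, 0 °C; DDQ (1.05 equiv), −20 °C; K2CO3 (cat.), MeOH, rt
Reagents that add atoms: none
Why: Soft enolisation gives the 1,3-bis(silyloxy)cyclohexa-1,3-diene, DDQ dehydrogenates it to the arene (dehydrogenative aromatisation of a silyl dienol ether) and methanolysis removes the three TMS groups; no stereocentre is touched.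

**Step 5**
Reactants: 10 3,4-bis(benzyloxy)benzaldehyde
Product: 11 (E)-3-[3,4-bis(benzyloxy)phenyl]prop-2-enal
Conditions: Ph3P=CHCHO, toluene, 80 °C
Reagents that add atoms: (triphenylphosphoranylidene)acetaldehyde O=CC=P(c1ccccc1)(c1ccccc1)c1ccccc1
Why: Wittig olefination with the stabilised formyl ylide gives the (E)-enal.

**Step 6**
Reactants: 9 2-(Ec*)benzene-1,3-diol; 11 (E)-3-[3,4-bis(benzyloxy)phenyl]prop-2-enal
Product: 13 8-(Ec*)-7-hydroxy-2α-ArB-2H-chromene, via styryl benzodioxaborin 12 (not isolated)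
Conditions: PhB(OH)2 (1.1 equiv), 4 Å MS, toluene, 50 °C; then 3,3'-bis(2,4,6-triisopropylphenyl)-BINOL N-triflylphosphoramide (10 mol %; the enantiomer that gives the drawn C2 configuration), −20 °C
Reagents that add atoms: none
Why: Proposed new method: PhB(OH)2 esterifies a phenol of C2-symmetric 9 and directs 1,2-addition to the enal carbonyl at the ortho carbon (Nagata-type templated hydroxyalkylation) to give benzodioxaborin 12. The chiral N-triflylphosphoramide then ionises its benzylic C–O bond to a 1-(2-hydroxyaryl)-3-arylallyl cation (the protonated vinyl o-quinone methide) held as a contact ion pair with the chiral anion, and 6-endo C–O closure (formal oxa-6π) at the B-ring terminus forms O1–C2 on the catalyst-dictated face, which sets C2 (the C4 epimers of 12 converge because C4 becomes sp2). Either phenol of 9 gives the same product, so the upper unit necessarily sits at C8. The closest known reactions are the racemic boronic-acid-mediated phenol–enal chromene annulation and the Brønsted-acid-catalysed enantioselective allylic etherification to 2H-chromenes through chiral ion pairs.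

**Step 7**
Reactants: 13 8-(Ec*)-7-hydroxy-2α-ArB-2H-chromene
Product: 16 8-(Ec*)-6-bromo-4β-methoxy-2α-ArB-chromane-3α,7-diol, via trans-bromohydrin 14 (not isolated), via cis-epoxide 15 (not isolated)
Conditions: NBS (2.1 equiv), THF–H2O, 0 °C; then K2CO3, MeOH, 0 °C to rt
Reagents that add atoms: N-bromosuccinimide O=C1CCC(=O)N1Br; water O; methanol CO
Why: NBS brominates C6 ortho to the phenol (SEAr) and delivers Br+ to C3 anti to the 2-aryl group with water opening at benzylic C4 (trans-bromohydrin). Base closes the epoxide by intramolecular SN2 with inversion at C3, so the C3 oxygen ends cis to the 2-aryl group (this sets C3), and methanol opens the labile benzylic epoxide at C4 to the stable 4-methyl ether.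

**Step 8**
Reactants: 17 (+)-catechin
Product: 18 5,7,3',4'-tetra-O-benzylcatechin
Conditions: BnBr, K2CO3, DMF, 0 °C to rt
Reagents that add atoms: benzyl bromide BrCc1ccccc1
Why: Williamson O-benzylation of the four phenols; no stereocentre is touched.

**Step 9**
Reactants: 16 8-(Ec*)-6-bromo-4β-methoxy-2α-ArB-chromane-3α,7-diol; 18 5,7,3',4'-tetra-O-benzylcatechin
Product: 19 Ec*-(4β→8)-[6-bromo-3',4'-di-O-benzylepifisetinidol]-(4β→8)-[5,7,3',4'-tetra-O-benzylcatechin]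
Conditions: 18 (3 equiv), TMSOTf (0.5 equiv), CH2Cl2, −40 to −10 °C
Reagents that add atoms: none
Why: Lewis-acid ionisation of the 4-OMe group (assisted by O1 and the para 7-oxygen) gives the C4 cation, which is attacked by C8 of tetra-O-benzylcatechin trans to the 3-OH, setting C4 of the middle unit as 4β (Friedel–Crafts-type flavan-4-yl/arene coupling as in procyanidin synthesis); every other activated arene position of 16 is blocked by Br or carbon, so it cannot self-condense.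

**Step 10**
Reactants: 19 Ec*-(4β→8)-[6-bromo-3',4'-di-O-benzylepifisetinidol]-(4β→8)-[5,7,3',4'-tetra-O-benzylcatechin]
Product: 20 epicatechin-(4β→8)-epifisetinidol-(4β→8)-catechin
Conditions: H2 (1 atm), Pd(OH)2/C, Et3N, THF–MeOH–H2O, rt
Reagents that add atoms: none
Why: Pd-catalysed hydrogenolysis removes the ten benzyl ethers and the three aryl bromides (Et3N traps HBr so the acid-labile interflavan bonds survive); no stereocentre is affected.

**Compound list**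
1 | (−)-epicatechin | Oc1cc(O)c2c(c1)O[C@H](c1ccc(O)c(O)c1)[C@H](O)C2 | starting material
2 | 5,7,3',4'-tetra-O-benzylepicatechin | C(c3ccccc3)Oc1cc(OCc3ccccc3)c2c(c1)O[C@H](c1ccc(OCc3ccccc3)c(OCc3ccccc3)c1)[C@H](O)C2 | intermediate
3 | 5,7,3',4'-tetra-O-benzyl-4β-(2-ethoxyethoxy)epicatechin | C(c3ccccc3)Oc1cc(OCc3ccccc3)c2c(c1)O[C@H](c1ccc(OCc3ccccc3)c(OCc3ccccc3)c1)[C@H](O)[C@H]2OCCOCC | intermediate
4 | 6,8-dibromo-5,7,3',4'-tetra-O-benzyl-4β-(2-ethoxyethoxy)epicatechin | C(c3ccccc3)Oc1c(Br)c(OCc3ccccc3)c2c(c1Br)O[C@H](c1ccc(OCc3ccccc3)c(OCc3ccccc3)c1)[C@H](O)[C@H]2OCCOCC | intermediate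
5 | cyclohexane-1,3-dione | O=C1CCCC(=O)C1 | starting material
6 | 2-(Ec*)cyclohexane-1,3-dione (drawn as diketone, enolised in solution) | C(c3ccccc3)Oc1c(Br)c(OCc3ccccc3)c2c(c1Br)O[C@H](c1ccc(OCc3ccccc3)c(OCc3ccccc3)c1)[C@H](O)[C@H]2C1C(=O)CCCC1=O | intermediate
7 | 2-(3-O-TMS-Ec*)-1,3-bis(trimethylsilyloxy)cyclohexa-1,3-diene | C(c3ccccc3)Oc1c(Br)c(OCc3ccccc3)c2c(c1Br)O[C@H](c1ccc(OCc3ccccc3)c(OCc3ccccc3)c1)[C@H](O[Si](C)(C)C)[C@H]2C1=C(O[Si](C)(C)C)CCC=C1O[Si](C)(C)C | intermediate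
8 | 2-(3-O-TMS-Ec*)-1,3-bis(trimethylsilyloxy)benzene | C(c3ccccc3)Oc1c(Br)c(OCc3ccccc3)c2c(c1Br)O[C@H](c1ccc(OCc3ccccc3)c(OCc3ccccc3)c1)[C@H](O[Si](C)(C)C)[C@H]2c1c(O[Si](C)(C)C)cccc1O[Si](C)(C)C | intermediate
9 | 2-(Ec*)benzene-1,3-diol | C(c3ccccc3)Oc1c(Br)c(OCc3ccccc3)c2c(c1Br)O[C@H](c1ccc(OCc3ccccc3)c(OCc3ccccc3)c1)[C@H](O)[C@H]2c1c(O)cccc1O | intermediate
10 | 3,4-bis(benzyloxy)benzaldehyde | O=Cc1ccc(OCc2ccccc2)c(OCc2ccccc2)c1 | starting material
11 | (E)-3-[3,4-bis(benzyloxy)phenyl]prop-2-enal | O=C/C=C/c1ccc(OCc2ccccc2)c(OCc2ccccc2)c1 | intermediate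
12 | 8-(Ec*)-7-hydroxy-2-phenyl-4-[(E)-2-ArB-ethenyl]-4H-1,3,2-benzodioxaborin (both C4 epimers) | C(c3ccccc3)Oc1c(Br)c(OCc3ccccc3)c2c(c1Br)O[C@H](c1ccc(OCc3ccccc3)c(OCc3ccccc3)c1)[C@H](O)[C@H]2c1c(O)ccc2c1OB(c1ccccc1)OC2/C=C/c1ccc(OCc3ccccc3)c(OCc3ccccc3)c1 | intermediate
13 | 8-(Ec*)-7-hydroxy-2α-ArB-2H-chromene (flav-3-ene; 2-aryl in the spatial sense of epicatechin C2, CIP 2S because C3 is sp2) | C(c3ccccc3)Oc1c(Br)c(OCc3ccccc3)c2c(c1Br)O[C@H](c1ccc(OCc3ccccc3)c(OCc3ccccc3)c1)[C@H](O)[C@H]2c1c(O)ccc2c1O[C@H](c1ccc(OCc3ccccc3)c(OCc3ccccc3)c1)C=C2 | intermediate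
14 | 8-(Ec*)-3β,6-dibromo-2α-ArB-chromane-4α,7-diol | C(c3ccccc3)Oc1c(Br)c(OCc3ccccc3)c2c(c1Br)O[C@H](c1ccc(OCc3ccccc3)c(OCc3ccccc3)c1)[C@H](O)[C@H]2c1c(O)c(Br)cc2c1O[C@H](c1ccc(OCc3ccccc3)c(OCc3ccccc3)c1)[C@@H](Br)[C@@H]2O | intermediate
15 | 8-(Ec*)-6-bromo-3α,4α-epoxy-2α-ArB-chroman-7-ol | C(c3ccccc3)Oc1c(Br)c(OCc3ccccc3)c2c(c1Br)O[C@H](c1ccc(OCc3ccccc3)c(OCc3ccccc3)c1)[C@H](O)[C@H]2c1c(O)c(Br)cc2c1O[C@H](c1ccc(OCc3ccccc3)c(OCc3ccccc3)c1)[C@@H]4O[C@H]24 | intermediate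
16 | 8-(Ec*)-6-bromo-4β-methoxy-2α-ArB-chromane-3α,7-diol | C(c3ccccc3)Oc1c(Br)c(OCc3ccccc3)c2c(c1Br)O[C@H](c1ccc(OCc3ccccc3)c(OCc3ccccc3)c1)[C@H](O)[C@H]2c1c(O)c(Br)cc2c1O[C@H](c1ccc(OCc3ccccc3)c(OCc3ccccc3)c1)[C@H](O)[C@H]2OC | intermediate
17 | (+)-catechin | Oc1cc(O)c2c(c1)O[C@H](c1ccc(O)c(O)c1)[C@@H](O)C2 | starting material
18 | 5,7,3',4'-tetra-O-benzylcatechin | C(c3ccccc3)Oc1cc(OCc3ccccc3)c2c(c1)O[C@H](c1ccc(OCc3ccccc3)c(OCc3ccccc3)c1)[C@@H](O)C2 | intermediate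
19 | Ec*-(4β→8)-[6-bromo-3',4'-di-O-benzylepifisetinidol]-(4β→8)-[5,7,3',4'-tetra-O-benzylcatechin] | C(c3ccccc3)Oc1c(Br)c(OCc3ccccc3)c2c(c1Br)O[C@H](c1ccc(OCc3ccccc3)c(OCc3ccccc3)c1)[C@H](O)[C@H]2c1c(O)c(Br)cc2c1O[C@H](c1ccc(OCc3ccccc3)c(OCc3ccccc3)c1)[C@H](O)[C@H]2c1c(OCc3ccccc3)cc(OCc3ccccc3)c2c1O[C@H](c1ccc(OCc3ccccc3)c(OCc3ccccc3)c1)[C@@H](O)C2 | intermediate
20 | epicatechin-(4β→8)-epifisetinidol-(4β→8)-catechin (CNP0270097.1) | Oc1cc(O)c2c(c1)O[C@H](c1ccc(O)c(O)c1)[C@H](O)[C@H]2c1c(O)ccc2c1O[C@H](c1ccc(O)c(O)c1)[C@H](O)[C@H]2c1c(O)cc(O)c2c1O[C@H](c1ccc(O)c(O)c1)[C@@H](O)C2 | target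

**Totals**
Total steps: 10. Longest linear sequence: 8 (steps 1, 2, 3, 4, 6, 7, 9, 10 from (−)-epicatechin).

**Steps most likely to fail**

Most at risk is step 6, the proposed new reaction. The ion-pair ring closure may give poor facial control on this hindered chiral substrate, and the acid may degrade the electron-rich flavene or cause 1,4-addition. The fallback uses known chemistry, sets out from 9 and returns at 13. Magnesium-mediated ortho-formylation of 9 (MgCl2, Et3N, paraformaldehyde, MeCN, reflux) gives 2,4-dihydroxy-3-(Ec*)benzaldehyde F1. The established diarylprolinol-silyl-ether-catalysed oxa-Michael/aldol condensation domino of this salicylaldehyde with enal 11 ((S)-α,α-diphenylprolinol TMS ether, 2-nitrobenzoic acid, toluene; the enantiomer is the one expected to place the 2-aryl group α) forms the O1–C2 bond enantioselectively and gives 8-(Ec*)-7-hydroxy-2α-ArB-2H-chromene-3-carbaldehyde F2. Decarbonylation with RhCl(PPh3)3 in hot toluene removes the formyl group and gives 13.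

Second is step 7. The bromohydrin carries a free para-phenol and can scramble at C4 or over-brominate, and the epoxide is very labile. The fallback sets out from 13 and returns at 16 without a halohydrin. Dimethyldioxirane (acetone, −40 °C) epoxidises C3=C4 anti to the 2-aryl group to give 8-(Ec*)-3β,4β-epoxy-2α-ArB-chroman-7-ol F3, which is not isolated. On warming with catalytic ZnBr2 it undergoes the Meinwald 1,2-hydride shift to 8-(Ec*)-7-hydroxy-2α-ArB-chroman-3-one F4. L-Selectride (THF, −78 °C) delivers hydride anti to the 2-aryl group and gives the 2,3-cis alcohol 8-(Ec*)-2α-ArB-chromane-3α,7-diol F5. DDQ in CH2Cl2–MeOH oxidises the 7-hydroxy-4-alkylphenol to its p-quinone methide, which adds methanol trans to the 3-OH to give 8-(Ec*)-4β-methoxy-2α-ArB-chromane-3α,7-diol F6. NBS (1 equiv, CH2Cl2, −40 °C) then brominates C6 and gives 16.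

Third is step 4. Bis-silylation next to the bulky flavanyl group may be incomplete, and DDQ could attack the doubly benzylic C4–H of the upper unit. The fallback sets out from 4, returns at 9 and needs no oxidant. Phloroglucinol is reduced with NaBH4 in water to 5-hydroxycyclohexane-1,3-dione F7. This is C-alkylated by 4 under the conditions of step 3 to give 2-(Ec*)-5-hydroxycyclohexane-1,3-dione F8. Mild acid (TsOH, toluene, 40 °C) eliminates water from the β-hydroxy ketone, and the cyclohexenedione tautomerises to resorcinol 9.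

**Further compounds**
F1 | step 6 | 2,4-dihydroxy-3-(Ec*)benzaldehyde | C(c3ccccc3)Oc1c(Br)c(OCc3ccccc3)c2c(c1Br)O[C@H](c1ccc(OCc3ccccc3)c(OCc3ccccc3)c1)[C@H](O)[C@H]2c1c(O)ccc(C=O)c1O
F2 | step 6 | 8-(Ec*)-7-hydroxy-2α-ArB-2H-chromene-3-carbaldehyde | C(c3ccccc3)Oc1c(Br)c(OCc3ccccc3)c2c(c1Br)O[C@H](c1ccc(OCc3ccccc3)c(OCc3ccccc3)c1)[C@H](O)[C@H]2c1c(O)ccc2c1O[C@H](c1ccc(OCc3ccccc3)c(OCc3ccccc3)c1)C(C=O)=C2
F3 | step 7 | 8-(Ec*)-3β,4β-epoxy-2α-ArB-chroman-7-ol | C(c3ccccc3)Oc1c(Br)c(OCc3ccccc3)c2c(c1Br)O[C@H](c1ccc(OCc3ccccc3)c(OCc3ccccc3)c1)[C@H](O)[C@H]2c1c(O)ccc2c1O[C@H](c1ccc(OCc3ccccc3)c(OCc3ccccc3)c1)[C@H]4O[C@@H]24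
F4 | step 7 | 8-(Ec*)-7-hydroxy-2α-ArB-chroman-3-one | C(c3ccccc3)Oc1c(Br)c(OCc3ccccc3)c2c(c1Br)O[C@H](c1ccc(OCc3ccccc3)c(OCc3ccccc3)c1)[C@H](O)[C@H]2c1c(O)ccc2c1O[C@H](c1ccc(OCc3ccccc3)c(OCc3ccccc3)c1)C(=O)C2
F5 | step 7 | 8-(Ec*)-2α-ArB-chromane-3α,7-diol | C(c3ccccc3)Oc1c(Br)c(OCc3ccccc3)c2c(c1Br)O[C@H](c1ccc(OCc3ccccc3)c(OCc3ccccc3)c1)[C@H](O)[C@H]2c1c(O)ccc2c1O[C@H](c1ccc(OCc3ccccc3)c(OCc3ccccc3)c1)[C@H](O)C2
F6 | step 7 | 8-(Ec*)-4β-methoxy-2α-ArB-chromane-3α,7-diol | C(c3ccccc3)Oc1c(Br)c(OCc3ccccc3)c2c(c1Br)O[C@H](c1ccc(OCc3ccccc3)c(OCc3ccccc3)c1)[C@H](O)[C@H]2c1c(O)ccc2c1O[C@H](c1ccc(OCc3ccccc3)c(OCc3ccccc3)c1)[C@H](O)[C@H]2OC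
F7 | step 4 | 5-hydroxycyclohexane-1,3-dione | O=C1CC(O)CC(=O)C1
F8 | step 4 | 2-(Ec*)-5-hydroxycyclohexane-1,3-dione | C(c3ccccc3)Oc1c(Br)c(OCc3ccccc3)c2c(c1Br)O[C@H](c1ccc(OCc3ccccc3)c(OCc3ccccc3)c1)[C@H](O)[C@H]2C1C(=O)CC(O)CC1=O
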